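Germacrane numbering is used throughout. The ring oxygen bridges C1 (hemiketal) and C4 (C–CH3). C5=C6 is the enol-lactone alkene, C6/C7/C11/C12 the butenolide, C13 the CH2OAc carbon, C8 the carbinol and C10 the tertiary acetate.
Enabling feature: C1 (ketone level) and C4 (fully substituted C–O) are 1,4-related, and their outer bonds C1–C10 and C4–C5 are cis on the oxolane. The hemiketal is therefore the Kornblum–DeLaMare isomer of a cis-3,6-disubstituted 1,2-dioxane (C1–C2–C3–C4–O–O) whose only α-hydrogen sits on C1.
Cuts: O–C1 (dioxane to oxolane ring contraction), C5=C6 (aldol then E1cB, which closes the ten-membered carbocycle over the two-atom O–O bridge) and C9–C10 (chelate Mukaiyama aldol). A temporary C5=C10 bond turns the dioxane into the O2 adduct of 1,3-dimethylcyclohexa-1,3-diene.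
Forward order: diene + 1O2 gives the bicyclic endoperoxide; ozonolysis removes the helper carbocycle; aldol with a 3-acetylfuran; furan to butenolide; macro-aldol; base cascade; desilylation and 13-acetylation.
Stereochemistry: C4 comes from a catalytic kinetic resolution of the endoperoxide. The cycloaddition ties C1 to C4, C1 relays to C10 (chelation) and C10 to C8 (syn reduction). C1 is then erased and reset by the bridge, and the ring fixes the C5=C6 geometry.

Key step: step 18

Assumption: the quinidine-derived catalyst is taken to consume the (1S,4R) enantiomer of 4; if the sense is the opposite, the quinine-derived pseudo-enantiomer (9-O-acetylcupreine) is used instead.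

Step 1
Reactants: 1 3-methylcyclohex-2-en-1-one
Product: 3 1,3-dimethylcyclohexa-1,3-diene, via tertiary allylic alcohol 2 (not isolated)
Conditions: MeMgBr, Et2O, 0 °C; then p-TsOH (cat.), pentane, rt
Reagents that add atoms: methylmagnesium bromide, C[Mg]Br
Why: 1,2-Grignard addition to the enone followed by acid-catalysed E1 dehydration through the symmetrical 1,3-dimethylcyclohexenyl cation should give the endocyclic conjugated diene as the equilibrium product; no stereocenter is formed.

Step 2
Reactants: 3 1,3-dimethylcyclohexa-1,3-diene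
Product: 4 rac-1,5-dimethyl-2,3-dioxabicyclo[2.2.2]oct-5-ene
Conditions: O2, tetraphenylporphyrin (cat.), visible light, CH2Cl2, 0 °C
Reagents that add atoms: dioxygen, O=O
Why: [4+2] cycloaddition of singlet oxygen to a cisoid cyclic 1,3-diene (ascaridole-type photooxygenation) adds both oxygens suprafacially, so C1–O and C4–O are cis and the C1/C4 relation is fixed by the bicycle.

Step 3
Reactants: 4 rac-1,5-dimethyl-2,3-dioxabicyclo[2.2.2]oct-5-ene
Product: 5 (1R,4S)-1,5-dimethyl-2,3-dioxabicyclo[2.2.2]oct-5-ene
Conditions: 9-O-acetylcupreidine (10 mol %), CH2Cl2, 0 °C, stopped a little beyond half conversion; chromatography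
Reagents that add atoms: none
Why: Proposed new method: the quinuclidine nitrogen of the bifunctional cinchona base removes the bridgehead C–H antiperiplanar to O–O while its phenol OH binds the departing oxygen; the closest known reaction is the catalytic desymmetrising Kornblum–DeLaMare rearrangement of meso bicyclic endoperoxides, where the catalyst tells the two enantiotopic bridgehead C–H bonds apart, and since each enantiomer of 4 offers its single C–H (the other bridgehead bears methyl) in one of these two orientations, one enantiomer should be consumed to the hydroxy enone and 5 should remain, which sets C4 as R.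

Step 4
Reactants: 5 (1R,4S)-1,5-dimethyl-2,3-dioxabicyclo[2.2.2]oct-5-ene
Product: 7 1-[(3S,6R)-6-(dimethoxymethyl)-6-methyl-1,2-dioxan-3-yl]ethan-1-one, via methoxy hydroperoxide acetal 6 (not isolated)
Conditions: O3, CH2Cl2/MeOH, −78 °C; p-TsOH (cat.), rt; NaHCO3; Me2S
Reagents that add atoms: ozone, [O-][O+]=O; methanol, CO
Why: Ozonolysis in methanol with unsymmetrical work-up: the carbonyl oxide should form on the more substituted C10 and be trapped by methanol, the free C5 aldehyde is acetalised, and Me2S reduces only the hydroperoxide and not the dialkyl peroxide, so the helper carbocycle is removed with C1 and C4 untouched.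

Step 5
Reactants: 8 furan-3,4-diyldimethanol
Product: 9 [4-({[tert-butyl(dimethyl)silyl]oxy}methyl)furan-3-yl]methanol
Conditions: NaH (1 equiv), THF, rt; TBSCl (1 equiv)
Reagents that add atoms: tert-butyldimethylsilyl chloride, CC(C)(C)[Si](C)(C)Cl
Why: Monosilylation of a symmetrical diol through its sparingly soluble monosodium alkoxide differentiates C13 from C8.

Step 6
Reactants: 9 [4-({[tert-butyl(dimethyl)silyl]oxy}methyl)furan-3-yl]methanol
Product: 10 4-({[tert-butyl(dimethyl)silyl]oxy}methyl)furan-3-carbaldehyde
Conditions: MnO2, CH2Cl2, rt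
Reagents that add atoms: none
Why: MnO2 oxidation of a furylic (benzylic-type) primary alcohol stops at the aldehyde.

Step 7
Reactants: 10 4-({[tert-butyl(dimethyl)silyl]oxy}methyl)furan-3-carbaldehyde
Product: 11 rac-1-[4-({[tert-butyl(dimethyl)silyl]oxy}methyl)furan-3-yl]ethan-1-ol
Conditions: MeMgBr, THF, −78 °C
Reagents that add atoms: methylmagnesium bromide, C[Mg]Br
Why: Grignard addition brings in C9; the carbinol centre is removed in the next step.

Step 8
Reactants: 11 rac-1-[4-({[tert-butyl(dimethyl)silyl]oxy}methyl)furan-3-yl]ethan-1-ol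
Product: 12 1-[4-({[tert-butyl(dimethyl)silyl]oxy}methyl)furan-3-yl]ethan-1-one
Conditions: MnO2, CH2Cl2, rt
Reagents that add atoms: none
Why: MnO2 oxidation of the secondary furylic alcohol gives the methyl ketone (C8=O, C9H3).

Step 9
Reactants: 12 1-[4-({[tert-butyl(dimethyl)silyl]oxy}methyl)furan-3-yl]ethan-1-one
Product: 13 tert-butyl(dimethyl)[(4-{1-[(trimethylsilyl)oxy]ethenyl}furan-3-yl)methoxy]silane
Conditions: TMSOTf, Et3N, CH2Cl2, 0 °C
Reagents that add atoms: trimethylsilyl triflate, C[Si](C)(C)OS(=O)(=O)C(F)(F)F
Why: Soft enolisation and O-silylation of a methyl ketone that can enolise in one direction only gives the C9 nucleophile in non-basic form.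

Step 10
Reactants: 7 1-[(3S,6R)-6-(dimethoxymethyl)-6-methyl-1,2-dioxan-3-yl]ethan-1-one; 13 tert-butyl(dimethyl)[(4-{1-[(trimethylsilyl)oxy]ethenyl}furan-3-yl)methoxy]silane
Product: 14 (3S)-3-[(3S,6R)-6-(dimethoxymethyl)-6-methyl-1,2-dioxan-3-yl]-3-hydroxy-1-[4-({[tert-butyl(dimethyl)silyl]oxy}methyl)furan-3-yl]butan-1-one
Conditions: TiCl4 (1.1 equiv), CH2Cl2, −78 °C, 7 then 13; pH 7 buffer at −78 °C
Reagents that add atoms: none
Why: Mukaiyama aldol addition under chelation control: TiCl4 ties the ketone oxygen to the ring oxygen on C1 in a five-membered chelate, so the enol silane attacks the face that carries H-1 rather than C2 and should give (10S), while the neopentyl, peroxy-substituted acetal ionises more slowly than the chelated ketone reacts.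

Step 11
Reactants: 14 aldol adduct (C8 ketone, C10 tertiary alcohol)
Product: 15 (1R,3S)-3-[(3S,6R)-6-(dimethoxymethyl)-6-methyl-1,2-dioxan-3-yl]-1-[4-({[tert-butyl(dimethyl)silyl]oxy}methyl)furan-3-yl]butane-1,3-diol
Conditions: Et2BOMe, THF/MeOH, −78 °C; NaBH4; AcOH; MeOH azeotrope
Reagents that add atoms: none
Why: Narasaka–Prasad reduction: the boron chelate of the β-hydroxy ketone places the dioxanyl group and the furyl group equatorial, and axial hydride delivery should give the 1,3-syn diol, which is (8R); borohydride leaves the dialkyl peroxide alone.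

Step 12
Reactants: 15 syn-1,3-diol
Product: 16 C8 tert-butyldimethylsilyl ether of 15
Conditions: TBSCl, imidazole, DMF, rt
Reagents that add atoms: tert-butyldimethylsilyl chloride, CC(C)(C)[Si](C)(C)Cl
Why: Silylation distinguishes the secondary furylic alcohol from the hindered tertiary alcohol on steric grounds.

Step 13
Reactants: 16 C8 silyl ether with free C10 alcohol
Product: 17 C10 acetate of 16
Conditions: Ac2O, DMAP, Et3N, CH2Cl2, 35 °C
Reagents that add atoms: acetic anhydride, CC(=O)OC(C)=O
Why: DMAP-catalysed acylation installs the tertiary acetate; the monocyclic chair dioxane should tolerate the amines because H-1 is axial there and gauche to O–O.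

Step 14
Reactants: 17 furan with C10 acetate
Product: 19 4-substituted 3-({[tert-butyl(dimethyl)silyl]oxy}methyl)furan-2(5H)-one (C12 carbonyl, C6H2), via hydroxybutenolide 18 (not isolated)
Conditions: O2, tetraphenylporphyrin (cat.), visible light, i-Pr2NEt, CH2Cl2, −78 °C; then NaBH4, MeOH, −20 °C; citric acid
Reagents that add atoms: dioxygen, O=O
Why: Furan photooxygenation ([4+2]) followed by base-induced Kornblum–DeLaMare opening, in which the hindered amine takes the less shielded bridgehead hydrogen next to CH2OTBS so that the carbonyl arises at C12; borohydride then reduces the masked C6 aldehyde and the hydroxy acid lactonises.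

Step 15
Reactants: 19 butenolide dimethyl acetal
Product: 20 butenolide aldehyde (C5 aldehyde on C4 of the dioxane)
Conditions: TESOTf, 2,6-lutidine, CH2Cl2, 0 °C; then H2O
Reagents that add atoms: water, O
Why: Acetal cleavage through the lutidinium salt under almost neutral conditions frees the aldehyde without harm to silyl ethers, acetate, lactone or peroxide.

Step 16
Reactants: 20 butenolide aldehyde
Product: 23 bridged macrocyclic aldol (C5–C6 bond, C5 hydroxyl, O–O bridge from C1 to C4), via silyloxyfuran 21 (not isolated), via aldol silyl ether 22 (not isolated)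
Conditions: TMSOTf, i-Pr2NEt, CH2Cl2 (1 mM, slow addition of 20), −78 to −30 °C; then AcOH/THF/H2O
Reagents that add atoms: none
Why: One-pot enol silylation and intramolecular vinylogous Mukaiyama aldol reaction (silylative aldol cyclisation of a butenolide aldehyde): the cis arms of the dioxane bring C5 and C6 together and the ring formed is ten-membered by either path round the dioxane; C5 and C6 are not controlled and both vanish in step 18.

Step 17
Reactants: 23 bridged macrocyclic aldol
Product: 24 C5 methanesulfonate of 23
Conditions: MsCl, Et3N, CH2Cl2, −40 °C; cold aqueous work-up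
Reagents that add atoms: methanesulfonyl chloride, CS(=O)(=O)Cl
Why: Sulfonylation turns the C5 hydroxyl into a far better leaving group than the silyloxy group on C13 and removes the free β-peroxy alcohol before stronger base is used.

Step 18
Reactants: 24 C5 methanesulfonate (1,2-dioxane bridge)
Product: 27 8,13-bis-O-(tert-butyldimethylsilyl) ether of the 13-deacetyl target (oxolane hemiketal bridge), via alkylidene endoperoxide 25 (not isolated), via hydroxy ketone 26 (not isolated)
Conditions: DBU (2.5 equiv), CH2Cl2, 0 °C to rt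
Reagents that add atoms: none
Why: DBU first removes the vinylogously acidic H-6 and E1cB loss of mesylate from C5 gives alkylidene butenolide 25; it then removes H-1, the only hydrogen α to the peroxide (C4 is quaternary), which stands antiperiplanar to O–O in the boat-shaped bridged dioxane, so C1=O forms as O–O breaks (Kornblum–DeLaMare rearrangement, a redox-neutral isomerisation in which the extruded ring oxygen becomes the carbonyl and later the hydroxyl oxygen). The C4 alkoxide of 26 then adds across the ring to the C1 ketone (5-exo-trig), so the six-membered ring C1–C2–C3–C4–O–O ends as the five-membered ring C1–C2–C3–C4–O with the C4–O bond, and hence (4R), untouched. The closest known reactions are the amine-induced isomerisation of bicyclic saturated endoperoxides to 4-hydroxy ketones and the base-induced dehydration of butenolide aldols to γ-alkylidene butenolides. The new centre C1 is controlled by the six-carbon bridge C5–C10: the C4 oxygen can reach only the ketone face that keeps C10 and C5 cis on the oxolane, which is (1S), and as a hemiketal the centre can also equilibrate to this sole bridged form. The alkene geometry is set by the ring, since only the isomer with C4 and C7 cis fits the bridged ten-membered ring. The selectivity needed is loss of the C5 rather than the C13 oxygen from the same dienolate, which mesylate against silyloxide secures, and if the peroxide opened first the C4 alkoxide would close a 4,5-epoxide that removal of H-6 reopens, so both orders converge on 27.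

Step 19
Reactants: 27 bis-silyl ether
Product: 28 13-deacetyl target (free C8, C13 and C1 hydroxyls)
Conditions: HF·pyridine, pyridine, THF, 0 °C to rt
Reagents that add atoms: none
Why: Buffered fluoride desilylation removes both silyl ethers and should leave the tertiary acetate, the hemiketal and the enol lactone intact.

Step 20
Reactants: 28 13-deacetyl target
Product: 29 (1S,4R,5E,8R,10S)-10,13-diacetoxy-1,8-dihydroxy-1,4-epoxygermacra-5,7(11)-dien-12,6-olide (CNP0203479.1)
Conditions: AcCl (1.05 equiv), 2,4,6-collidine, CH2Cl2, −78 °C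
Reagents that add atoms: acetyl chloride, CC(=O)Cl
Why: Low-temperature acylation with a hindered pyridine base is selective for the primary allylic C13 alcohol over the hindered secondary C8 alcohol and the tertiary hemiketal hydroxyl, and it avoids the basic conditions that could move the C10 acetate.

Compound list
1 | 3-methylcyclohex-2-en-1-one | CC1=CC(=O)CCC1 | starting material
2 | 1,3-dimethylcyclohex-2-en-1-ol (racemic) | CC1=CC(C)(O)CCC1 | intermediate
3 | 1,3-dimethylcyclohexa-1,3-diene | CC1=CC(C)=CCC1 | intermediate
4 | rac-1,5-dimethyl-2,3-dioxabicyclo[2.2.2]oct-5-ene (relative configuration fixed by the bicycle) | CC1=CC2(C)CCC1OO2 | intermediate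
5 | (1R,4S)-1,5-dimethyl-2,3-dioxabicyclo[2.2.2]oct-5-ene | CC1=C[C@@]2(C)CC[C@@H]1OO2 | intermediate
6 | (3S,6R)-6-(dimethoxymethyl)-3-(1-hydroperoxy-1-methoxyethyl)-6-methyl-1,2-dioxane (epimers at the hydroperoxy carbon) | COC(C)(OO)[C@@H]1CC[C@](C)(C(OC)OC)OO1 | intermediate
7 | 1-[(3S,6R)-6-(dimethoxymethyl)-6-methyl-1,2-dioxan-3-yl]ethan-1-one | CC(=O)[C@@H]1CC[C@](C)(C(OC)OC)OO1 | intermediate
8 | furan-3,4-diyldimethanol | OCc1cocc1CO | starting material
9 | [4-({[tert-butyl(dimethyl)silyl]oxy}methyl)furan-3-yl]methanol | CC(C)(C)[Si](C)(C)OCc1cocc1CO | intermediate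
10 | 4-({[tert-butyl(dimethyl)silyl]oxy}methyl)furan-3-carbaldehyde | CC(C)(C)[Si](C)(C)OCc1cocc1C=O | intermediate
11 | rac-1-[4-({[tert-butyl(dimethyl)silyl]oxy}methyl)furan-3-yl]ethan-1-ol | CC(O)c1cocc1CO[Si](C)(C)C(C)(C)C | intermediate
12 | 1-[4-({[tert-butyl(dimethyl)silyl]oxy}methyl)furan-3-yl]ethan-1-one | CC(=O)c1cocc1CO[Si](C)(C)C(C)(C)C | intermediate
13 | trimethylsilyl enol ether of 12 | C=C(O[Si](C)(C)C)c1cocc1CO[Si](C)(C)C(C)(C)C | intermediate
14 | aldol adduct, (10S) tertiary alcohol, C8 ketone, (1S,4R)-dioxane | O=C(C[C@](C)(O)[C@@H]1CC[C@](C)(C(OC)OC)OO1)c1cocc1CO[Si](C)(C)C(C)(C)C | intermediate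
15 | (8R,10S) syn-1,3-diol | O[C@H](C[C@](C)(O)[C@@H]1CC[C@](C)(C(OC)OC)OO1)c1cocc1CO[Si](C)(C)C(C)(C)C | intermediate
16 | C8 TBS ether, free C10 alcohol | CC(C)(C)[Si](C)(C)O[C@H](C[C@](C)(O)[C@@H]1CC[C@](C)(C(OC)OC)OO1)c1cocc1CO[Si](C)(C)C(C)(C)C | intermediate
17 | C8 TBS ether, C10 acetate, furan | CC(C)(C)[Si](C)(C)O[C@H](C[C@](C)(OC(C)=O)[C@@H]1CC[C@](C)(C(OC)OC)OO1)c1cocc1CO[Si](C)(C)C(C)(C)C | intermediate
18 | 5-hydroxybutenolide (C12 carbonyl, C6 lactol, epimers at C6) | CC(C)(C)[Si](C)(C)OCC1=C(C(O)OC1=O)[C@@H](C[C@](C)(OC(C)=O)[C@@H]2CC[C@](C)(C(OC)OC)OO2)O[Si](C)(C)C(C)(C)C | intermediate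
19 | butenolide dimethyl acetal | CC(C)(C)[Si](C)(C)OCC1=C(COC1=O)[C@@H](C[C@](C)(OC(C)=O)[C@@H]2CC[C@](C)(C(OC)OC)OO2)O[Si](C)(C)C(C)(C)C | intermediate
20 | butenolide aldehyde | CC(C)(C)[Si](C)(C)OCC1=C(COC1=O)[C@@H](C[C@](C)(OC(C)=O)[C@@H]2CC[C@](C)(C=O)OO2)O[Si](C)(C)C(C)(C)C | intermediate
21 | 2-(trimethylsilyloxy)furan aldehyde | CC(C)(C)[Si](C)(C)OCc1c(O[Si](C)(C)C)occ1[C@@H](C[C@](C)(OC(C)=O)[C@@H]2CC[C@](C)(C=O)OO2)O[Si](C)(C)C(C)(C)C | intermediate
22 | bridged macrocyclic aldol, C5 trimethylsilyl ether (C5/C6 epimers) | CC(C)(C)[Si](C)(C)OCC1=C2[C@H](O[Si](C)(C)C(C)(C)C)C[C@](C)(OC(C)=O)[C@@H]3CC[C@@](C)(OO3)C(O[Si](C)(C)C)C2OC1=O | intermediate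
23 | bridged macrocyclic aldol, free C5 hydroxyl (C5/C6 epimers) | CC(C)(C)[Si](C)(C)OCC1=C2[C@H](O[Si](C)(C)C(C)(C)C)C[C@](C)(OC(C)=O)[C@@H]3CC[C@@](C)(OO3)C(O)C2OC1=O | intermediate
24 | C5 methanesulfonate of 23 (C5/C6 epimers) | CC(C)(C)[Si](C)(C)OCC1=C2[C@H](O[Si](C)(C)C(C)(C)C)C[C@](C)(OC(C)=O)[C@@H]3CC[C@@](C)(OO3)C(OS(C)(=O)=O)C2OC1=O | intermediate
25 | (5E)-alkylidene butenolide with 1,4-epidioxy bridge, (1S,4R,8R,10S) | CC(C)(C)[Si](C)(C)OCC1=C2/C(=C\[C@@]3(C)CC[C@H](OO3)[C@@](C)(OC(C)=O)C[C@H]2O[Si](C)(C)C(C)(C)C)OC1=O | intermediate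
26 | 4-hydroxy-1-oxo ten-membered ring ketone (open form) | CC(C)(C)[Si](C)(C)OCC1=C2/C(=C\[C@](C)(O)CCC(=O)[C@@](C)(OC(C)=O)C[C@H]2O[Si](C)(C)C(C)(C)C)OC1=O | intermediate
27 | 8,13-bis-O-TBS ether of the 13-deacetyl target | CC(C)(C)[Si](C)(C)OCC1=C2/C(=C\[C@@]3(C)CC[C@](O)(O3)[C@@](C)(OC(C)=O)C[C@H]2O[Si](C)(C)C(C)(C)C)OC1=O | intermediate
28 | 13-deacetyl target | OCC1=C2/C(=C\[C@@]3(C)CC[C@](O)(O3)[C@@](C)(OC(C)=O)C[C@H]2O)OC1=O | intermediate
29 | (1S,4R,5E,8R,10S)-10,13-diacetoxy-1,8-dihydroxy-1,4-epoxygermacra-5,7(11)-dien-12,6-olide | CC(=O)OCC1=C2/C(=C\[C@@]3(C)CC[C@](O)(O3)[C@@](C)(OC(C)=O)C[C@H]2O)OC1=O | target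

Total step count: 20. Longest linear sequence: 16 steps (steps 5–20 from 8); the other branch (steps 1–4, then 10–20) has 15.

Steps most likely to fail

Step 3 (Proposed new method). The rate difference between the two enantiomers may be too small, or an uncatalysed rearrangement may erode it, so the recovered endoperoxide stays partly racemic. The fallback is a classical resolution through diastereomeric acetals; it sets out from 4 and returns at 7. Racemic 4 would be ozonised with plain Me2S work-up to the racemic cis keto aldehyde F1. This would be condensed with (R,R)-hydrobenzoin (PPTS, MgSO4, CH2Cl2) to two diastereomeric dioxolanes. The (3S,6R) isomer, hydrobenzoin acetal F2, would be separated by chromatography or crystallisation and exchanged with MeOH/HC(OMe)3 and catalytic p-TsOH into 7.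

Step 16. Oligomerisation may outrun ring closure, because the dioxane must leave its chair to let the two arms meet, and the silyl triflate may start heterolysis of the peroxide. The fallback closes the ring by olefination instead of aldol addition; it sets out from 18 and returns at 25. Hydroxybutenolide 18 would be isolated instead of being reduced. It would be treated with diethyl phosphite and Et3N (Pudovik addition to its open aldehyde form) and then with acid to relactonise, giving γ-phosphono butenolide F3. Acetal cleavage as in step 15 would give phosphonate aldehyde F4. An intramolecular Horner–Wadsworth–Emmons reaction (LiCl, i-Pr2NEt, MeCN, high dilution) would close the ring directly at the alkene level to 25, which is then taken through the second half of step 18.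

Step 10. Several things may go wrong here:
- enolisation of the ketone toward C1 with loss of the peroxide;
- attack of the enol silane on the acetal;
- poor facial selectivity if the peroxide oxygen chelates weakly;
- fragmentation of the β-peroxy alkoxide before the quench.

The fallback uses a preformed neutral metal enolate; it sets out from 13 and 7 and returns at 14. Enol silane 13 would be brominated with NBS to bromo ketone F5. Its zinc enolate (activated Zn, THF, 0 °C, decanted from excess metal; Reformatsky reaction) is non-basic and itself chelating, and it would be added to 7 at −78 °C to give 14.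

Further compounds
F1 | step 3 | rac-cis-6-acetyl-3-methyl-1,2-dioxane-3-carbaldehyde (racemate, one enantiomer drawn) | CC(=O)[C@@H]1CC[C@](C)(C=O)OO1
F2 | step 3 | 1-{(3S,6R)-6-[(4R,5R)-4,5-diphenyl-1,3-dioxolan-2-yl]-6-methyl-1,2-dioxan-3-yl}ethan-1-one | CC(=O)[C@@H]1CC[C@](C)(C2O[C@H](c3ccccc3)[C@@H](c3ccccc3)O2)OO1
F3 | step 16 | diethyl C6-phosphonate of butenolide dimethyl acetal 19 (epimers at C6) | CCOP(=O)(OCC)C1OC(=O)C(CO[Si](C)(C)C(C)(C)C)=C1[C@@H](C[C@](C)(OC(C)=O)[C@@H]2CC[C@](C)(C(OC)OC)OO2)O[Si](C)(C)C(C)(C)C
F4 | step 16 | diethyl C6-phosphonate of butenolide aldehyde 20 (epimers at C6) | CCOP(=O)(OCC)C1OC(=O)C(CO[Si](C)(C)C(C)(C)C)=C1[C@@H](C[C@](C)(OC(C)=O)[C@@H]2CC[C@](C)(C=O)OO2)O[Si](C)(C)C(C)(C)C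
F5 | step 10 | 2-bromo-1-[4-({[tert-butyl(dimethyl)silyl]oxy}methyl)furan-3-yl]ethan-1-one | O=C(CBr)c1cocc1CO[Si](C)(C)C(C)(C)C
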